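## Retrosynthetic overview
1. The target comes from its 5,7,3',4'-tetraacetate by ester aminolysis, which does not touch the stereocentres.
2. That tetraacetate comes from acyclic 6-geranylluteolin tetraacetate. One enantioselective, proton-started cation-olefin cyclisation ended by water makes the ring C–C bond, the C–OH bond and both stereocentres.
3. 6-Geranylluteolin tetraacetate comes from luteolin and geranyl bromide by C6 C-geranylation (the prenyltransferase step of the plant) and peracetylation in the same flask.
4. Ring order: rings A, C and B are bought with luteolin. The cyclohexane ring is the only ring formed, and it is formed last, as in the plant.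

Assumption: the (S,S) antipode of the chiral acid is taken to give the (1S,2S) series. The sense is checked on the first run against the rotation of the natural product, and the equally available (R,R) antipode is used if it is opposite.

## Route

Step 1
Reactants: 1 luteolin; 2 geranyl bromide
Product: 4 6-geranylluteolin 5,7,3',4'-tetraacetate, via 6-geranylluteolin 3 (not isolated)
Conditions: NaOMe (2.2 equiv), 2 (1.3 equiv), MeOH, argon, 0 °C to 40 °C, 16 h; evaporate; Ac2O (12 equiv), pyridine, DMAP (10 mol %), 40 °C, 12 h; SiO2 separation from the 8-isomer and the O-geranyl ethers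
Reagents that add atoms: acetic anhydride, CC(=O)OC(C)=O
Why: Nuclear geranylation (phenoxide C-alkylation, SN2 at the primary allylic bromide so the E-alkene is kept) of the ambident ring A phenoxide in a protic solvent that shields oxygen, at C6 between the two oxygen donors, followed by in-flask peracetylation (nucleophilic acyl substitution), which makes the 6-isomer separable from the 8-isomer and masks all four phenols; no stereocentre is formed.

Step 2
Reactants: 4 6-geranylluteolin 5,7,3',4'-tetraacetate
Product: 5 6-{[(1S,2S)-2-hydroxy-2,6,6-trimethylcyclohexyl]methyl}luteolin 5,7,3',4'-tetraacetate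
Conditions: {[(S)-3,3'-Ar2-BINOL]P(=NSO2CF3)}2NH (Ar = 9,9-dimethylfluoren-2-yl, 5 mol %), H2O (10 equiv), (CF3)3COH/CH2Cl2 4:1, −10 °C, 72 h; Et3N quench; recrystallise to raise ee
Reagents that add atoms: water, O
Why: Proposed new method: an enantioselective proton-initiated cation-olefin cyclisation ended by external water, in which the confined chiral imidodiphosphorimidate acid protonates the terminal Me2C=CH alkene of the chair-folded E-geranyl chain, the inner alkene CH attacks the developing Me2C cation on one enantioface (sets C1' as S) and water adds anti at the methyl-bearing carbon (sets C2' as S, with OH and CH2Ar trans-diequatorial and CH3 axial), while the acetates take away the 5- and 7-OH that would otherwise close a hexahydroxanthene and make the arene too poor to lose the side chain; the closest known reaction types are the chiral Brønsted-acid cyclisations of 2-geranylphenols and of homofarnesol, which end on an internal oxygen, and the water-ended cyclisations with Hg(OTf)2 or in terpene cyclases, which give equatorial tertiary alcohols.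

Step 3
Reactants: 5 6-{[(1S,2S)-2-hydroxy-2,6,6-trimethylcyclohexyl]methyl}luteolin 5,7,3',4'-tetraacetate
Product: 6 6-{[(1S,2S)-2-hydroxy-2,6,6-trimethylcyclohexyl]methyl}luteolin (target)
Conditions: NH3 in MeOH (7 mol/L, 20 equiv), THF, argon, 0 °C, 2 h; evaporate; pH 5 buffer wash
Reagents that add atoms: none
Why: Aminolysis of aryl acetates (nucleophilic acyl substitution) is fast at 0 °C because phenoxides are good leaving groups, and the free tertiary alcohol, the flavone and both stereocentres stay untouched because nothing acidic is present to ionise C2'.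

## Compound list
1 | luteolin, 2-(3,4-dihydroxyphenyl)-5,7-dihydroxychromen-4-one | O=c1cc(-c2ccc(O)c(O)c2)oc2cc(O)cc(O)c12 | starting material
2 | geranyl bromide, (2E)-1-bromo-3,7-dimethylocta-2,6-diene | CC(C)=CCC/C(C)=C/CBr | starting material
3 | 6-geranylluteolin, luteolin carrying the (2E)-3,7-dimethylocta-2,6-dienyl chain on C6 | CC(C)=CCC/C(C)=C/Cc1c(O)cc2oc(-c3ccc(O)c(O)c3)cc(=O)c2c1O | intermediate
4 | 6-geranylluteolin 5,7,3',4'-tetraacetate | CC(C)=CCC/C(C)=C/Cc1c(OC(C)=O)cc2oc(-c3ccc(OC(C)=O)c(OC(C)=O)c3)cc(=O)c2c1OC(C)=O | intermediate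
5 | 6-{[(1S,2S)-2-hydroxy-2,6,6-trimethylcyclohexyl]methyl}luteolin 5,7,3',4'-tetraacetate (OH trans to CH2Ar) | CC1(C)CCC[C@](C)(O)[C@H]1Cc1c(OC(C)=O)cc2oc(-c3ccc(OC(C)=O)c(OC(C)=O)c3)cc(=O)c2c1OC(C)=O | intermediate
6 | 6-{[(1S,2S)-2-hydroxy-2,6,6-trimethylcyclohexyl]methyl}luteolin | CC1(C)CCC[C@](C)(O)[C@H]1Cc1c(O)cc2oc(-c3ccc(O)c(O)c3)cc(=O)c2c1O | target

## Step count and risks
Total step count: 3. Longest linear sequence: 3.

**Step 2 is the most likely to fail.**
- Water may level the acid.
- The terminal alkene may simply hydrate without ring closure.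
- The cation may lose a proton instead of taking up water.
- The basic pyrone carbonyl may hold the catalyst and lower both rate and ee.

The fallback sets out from 4 and comes back at 5. The same acid is used strictly dry, so the cation ends by proton loss. This gives 6-{[(1S)-2,2-dimethyl-6-methylidenecyclohexyl]methyl}luteolin tetraacetate F5 together with 6-{[(1S)-2,6,6-trimethylcyclohex-2-en-1-yl]methyl}luteolin tetraacetate F6, both with C1' already set. A Mukaiyama hydration (Co(acac)2, PhSiH3, O2, THF, room temperature) then turns both alkenes into the same tertiary C2' radical. O2 takes that radical from the face away from the axial C6' methyl, which gives the equatorial alcohol 5.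

**Step 1 is the second risk.** C8 alkylation, 7-O and 4'-O ethers and double alkylation compete, so only about 15–25 % of 4 is expected.

The fallback sets out from 1 (with 2 for the side chain) and comes back at 4.
- Ac2O (3.2 equiv) in pyridine at 0 °C spares the chelated 5-OH and gives luteolin 7,3',4'-triacetate F1.
- [BnNMe3][ICl2] with CaCO3 in CH2Cl2–MeOH iodinates ortho to the only free phenol and gives 6-iodoluteolin 7,3',4'-triacetate F2.
- Ac2O with DMAP gives 6-iodoluteolin tetraacetate F3.
- Stille coupling of F3 with (E)-geranyltributylstannane F4 (made from 2 and Bu3SnLi), using Pd2(dba)3, AsPh3 and LiCl in DMF at 60 °C, places the chain at C6 without ambiguity and gives 4.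

**Step 3 is the third risk.** Ammonia may add to the pyrone, and the catechol may oxidise in the basic medium.

The fallback sets out from 3 and comes back at 6.
- In the flask of step 1, benzyl chloroformate in pyridine takes the place of Ac2O and gives 6-geranylluteolin tetrakis(benzyl carbonate) F7.
- The cyclisation of step 2 gives 6-{[(1S,2S)-2-hydroxy-2,6,6-trimethylcyclohexyl]methyl}luteolin tetrakis(benzyl carbonate) F8.
- Neutral hydrogenolysis (H2 at 1 atm, Pd/C, EtOAc, room temperature) frees 6. No side-chain alkene is left at that stage.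

## Further compounds
F1 | step 1 | luteolin 7,3',4'-triacetate | CC(=O)Oc1cc(O)c2c(=O)cc(-c3ccc(OC(C)=O)c(OC(C)=O)c3)oc2c1
F2 | step 1 | 6-iodoluteolin 7,3',4'-triacetate | CC(=O)Oc1cc2oc(-c3ccc(OC(C)=O)c(OC(C)=O)c3)cc(=O)c2c(O)c1I
F3 | step 1 | 6-iodoluteolin tetraacetate | CC(=O)Oc1cc2oc(-c3ccc(OC(C)=O)c(OC(C)=O)c3)cc(=O)c2c(OC(C)=O)c1I
F4 | step 1 | (E)-geranyltributylstannane | CC(C)=CCC/C(C)=C/C[Sn](CCCC)(CCCC)CCCC
F5 | step 2 | 6-{[(1S)-2,2-dimethyl-6-methylidenecyclohexyl]methyl}luteolin tetraacetate | C=C1CCCC(C)(C)[C@@H]1Cc1c(OC(C)=O)cc2oc(-c3ccc(OC(C)=O)c(OC(C)=O)c3)cc(=O)c2c1OC(C)=O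
F6 | step 2 | 6-{[(1S)-2,6,6-trimethylcyclohex-2-en-1-yl]methyl}luteolin tetraacetate | CC1=CCCC(C)(C)[C@@H]1Cc1c(OC(C)=O)cc2oc(-c3ccc(OC(C)=O)c(OC(C)=O)c3)cc(=O)c2c1OC(C)=O
F7 | step 3 | 6-geranylluteolin tetrakis(benzyl carbonate) | CC(C)=CCC/C(C)=C/Cc1c(OC(=O)OCc2ccccc2)cc2oc(-c3ccc(OC(=O)OCc4ccccc4)c(OC(=O)OCc4ccccc4)c3)cc(=O)c2c1OC(=O)OCc1ccccc1
F8 | step 3 | 6-{[(1S,2S)-2-hydroxy-2,6,6-trimethylcyclohexyl]methyl}luteolin tetrakis(benzyl carbonate) | CC1(C)CCC[C@](C)(O)[C@H]1Cc1c(OC(=O)OCc2ccccc2)cc2oc(-c3ccc(OC(=O)OCc4ccccc4)c(OC(=O)OCc4ccccc4)c3)cc(=O)c2c1OC(=O)OCc1ccccc1
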